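Everything rests on cutting the O1–C8a bond of the 2H-chromene (pyran ring) of the benzophenone. In the chromene, ring-fusion carbon C8a stands para to the C6 carbonyl, so a fluorine placed on C8a is an activated leaving group; a tertiary alkoxide carried on a cis-alkenyl arm at C4a can reach only that carbon. One base-mediated addition–elimination therefore closes the pyran with the linear fusion already written into the halogen pattern. The precursor is a 2,4-difluorobenzophenone carrying a (Z)-3-hydroxy-3-methylbut-1-enyl group at C5 and the prenylated, TIPS-protected ring A; the remaining ortho fluorine later becomes the C7 hydroxyl.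

Key step: step 8

Remark: the target has no stereocentre or other stereogenic element, so there is no enantiomer to select; the only stereochemical element in the route is the Z alkene of 17, which is consumed in step 8. Prenyl = 3-methylbut-2-en-1-yl throughout.

Step 1
Reactants: 1 1,3-dibromobenzene; 2 prenyl bromide (1-bromo-3-methylbut-2-ene)
Product: 4 1,3-dibromo-2-(3-methylbut-2-en-1-yl)benzene, via (2,6-dibromophenyl)lithium 3 (not isolated)
Conditions: LDA (1.05 equiv), THF, −78 °C; then CuBr·SMe2 (0.2 equiv), 2 (1.3 equiv), −78 °C → 0 °C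
Reagents that add atoms: none
Why: Directed ortho-lithiation removes the proton flanked by both bromines (the anion is kept at −78 °C so that no aryne forms), and copper-catalysed allylic alkylation then joins the aryl carbon to the unsubstituted CH2 end of prenyl bromide in the SN2 sense, which gives the normal prenyl group.

Step 2
Reactants: 4 1,3-dibromo-2-(3-methylbut-2-en-1-yl)benzene
Product: 7 3-bromo-2-(3-methylbut-2-en-1-yl)phenol, via aryllithium 5 (not isolated), via lithium aryltrimethoxyborate 6 (not isolated)
Conditions: n-BuLi (1.0 equiv), THF, −78 °C; B(OMe)3, −78 °C → rt; 30% H2O2, 2 M NaOH, 0 °C → rt; then 1 M HCl to pH 5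
Reagents that add atoms: hydrogen peroxide, OO
Why: Mono bromine–lithium exchange (the aryl anion resists a second exchange), borylation and alkaline peroxide oxidation of the aryl–boron bond by 1,2-aryl shift from boron to oxygen should give the phenol without acid and without touching the trisubstituted alkene.

Step 3
Reactants: 7 3-bromo-2-(3-methylbut-2-en-1-yl)phenol
Product: 8 [3-bromo-2-(3-methylbut-2-en-1-yl)phenoxy]tri(propan-2-yl)silane
Conditions: TIPSCl (1.2 equiv), imidazole (2.5 equiv), DMF, rt
Reagents that add atoms: triisopropylsilyl chloride, CC(C)[Si](Cl)(C(C)C)C(C)C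
Why: Standard silylation of a phenol; the bulky aryl TIPS ether tolerates n-BuLi at −78 °C, amine bases and NaH, and it can be removed at the end with fluoride instead of acid.

Step 4
Reactants: 9 5-bromo-2,4-difluorobenzoic acid
Product: 11 5-bromo-2,4-difluoro-N-methoxy-N-methylbenzamide, via acyl imidazole 10 (not isolated)
Conditions: CDI (1.2 equiv), CH2Cl2, rt; then MeNH(OMe)·HCl (1.5 equiv), rt
Reagents that add atoms: N,O-dimethylhydroxylamine hydrochloride, CNOC.Cl
Why: Weinreb amide formation through the acyl imidazolide proceeds under nearly neutral conditions at room temperature, under which neither activated C–F bond is displaced.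

Step 5
Reactants: 11 5-bromo-2,4-difluoro-N-methoxy-N-methylbenzamide; 12 2-methylbut-3-yn-2-ol
Product: 13 2,4-difluoro-5-(3-hydroxy-3-methylbut-1-yn-1-yl)-N-methoxy-N-methylbenzamide
Conditions: PdCl2(PPh3)2 (3 mol%), CuI (5 mol%), Et3N/THF (degassed), 60 °C
Reagents that add atoms: none
Why: Sonogashira coupling at the only C–Br bond, which the ortho fluorine activates for oxidative addition, with a tertiary amine too hindered to displace fluoride; installing the alkyne here removes the aryl bromide before any organolithium is used.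

Step 6
Reactants: 8 [3-bromo-2-(3-methylbut-2-en-1-yl)phenoxy]tri(propan-2-yl)silane; 13 2,4-difluoro-5-(3-hydroxy-3-methylbut-1-yn-1-yl)-N-methoxy-N-methylbenzamide
Product: 16 [2,4-difluoro-5-(3-hydroxy-3-methylbut-1-yn-1-yl)phenyl][2-(3-methylbut-2-en-1-yl)-3-(triisopropylsilyloxy)phenyl]methanone, via aryllithium 14 (not isolated), via magnesium alkoxide 15 (not isolated)
Conditions: 8 (1.25 equiv), n-BuLi (1.2 equiv), THF, −78 °C; separately 13, i-PrMgCl (1.0 equiv), THF, −78 °C; combine, −78 °C → −20 °C; then cold 0.5 M HCl
Reagents that add atoms: none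
Why: Bromine–lithium exchange gives aryllithium 14, which adds only once to the Weinreb amide because the N,O-chelated tetrahedral adduct persists until the quench (Weinreb ketone synthesis); the tertiary alcohol is masked beforehand as its chloromagnesium alkoxide so that it does not consume 14, and no aryl bromide remains that could scramble with the aryllithium.

Step 7
Reactants: 16 [2,4-difluoro-5-(3-hydroxy-3-methylbut-1-yn-1-yl)phenyl][2-(3-methylbut-2-en-1-yl)-3-(triisopropylsilyloxy)phenyl]methanone
Product: 17 (Z)-[2,4-difluoro-5-(3-hydroxy-3-methylbut-1-en-1-yl)phenyl][2-(3-methylbut-2-en-1-yl)-3-(triisopropylsilyloxy)phenyl]methanone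
Conditions: H2 (1 atm), Lindlar catalyst (Pd/CaCO3, Pb-poisoned), quinoline, EtOAc, rt, stopped after 1 equiv H2
Reagents that add atoms: none
Why: Lindlar semihydrogenation delivers both hydrogens to one face of the alkyne on the poisoned palladium surface and so sets the Z alkene that step 8 needs, while the trisubstituted prenyl alkene, the diaryl ketone, the C–F bonds and the silyl ether should be inert.

Step 8
Reactants: 17 (Z)-[2,4-difluoro-5-(3-hydroxy-3-methylbut-1-en-1-yl)phenyl][2-(3-methylbut-2-en-1-yl)-3-(triisopropylsilyloxy)phenyl]methanone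
Product: 19 (7-fluoro-2,2-dimethyl-2H-chromen-6-yl)[2-(3-methylbut-2-en-1-yl)-3-(triisopropylsilyloxy)phenyl]methanone, via sodium alkoxide 18 (not isolated)
Conditions: NaH (1.3 equiv), THF (0.02 M), 0 °C → 40 °C
Reagents that add atoms: none
Why: NaH converts the tertiary alcohol into alkoxide 18, whose oxygen adds to the fluorine-bearing carbon para to the ketone (C4 of the benzophenone, the future C8a) to give a cyclohexadienyl anion delocalised onto the carbonyl, and loss of fluoride restores the arene (addition–elimination SNAr). The closest known reaction type is the intramolecular SNAr etherification of carbonyl-activated fluoroarenes by tethered alkoxides used for chromans and benzofurans, here with a tertiary alkoxide. The six-membered pyran closes by attack of oxygen on an sp2 ring carbon, formally 6-exo-trig with respect to the C8a=C8 π bond, which is a favoured mode. No stereocentre is created; the Z alkene from step 7 and the gem-dimethyl group hold the oxygen within bonding distance of C8a. The step needs site selectivity between two activated C–F bonds, and the tether secures it because it reaches only the carbon next to C4a, while high dilution should suppress intermolecular attack at the ortho fluorine. Sodium fluoride is insoluble in THF, so the aryl silyl ether should survive, and the basic medium leaves the prenyl group alone.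

Step 9
Reactants: 19 (7-fluoro-2,2-dimethyl-2H-chromen-6-yl)[2-(3-methylbut-2-en-1-yl)-3-(triisopropylsilyloxy)phenyl]methanone
Product: 21 (7-hydroxy-2,2-dimethyl-2H-chromen-6-yl)[2-(3-methylbut-2-en-1-yl)-3-(triisopropylsilyloxy)phenyl]methanone, via sulfonylethyl ether 20 (not isolated)
Conditions: MeSO2CH2CH2OH (1.5 equiv), NaH (3 equiv), DMF, 0 °C → rt; then 1 M HCl to pH 4
Reagents that add atoms: 2-(methylsulfonyl)ethanol, CS(=O)(=O)CCO
Why: Intermolecular SNAr of the primary alkoxide at C7–F, ortho to the ketone, followed by base-induced E1cB loss of methyl vinyl sulfone from ether 20, should free the phenoxide, which as a vinylogous carboxylate resists further attack; any silyl ether cleaved here only anticipates step 10.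

Step 10
Reactants: 21 (7-hydroxy-2,2-dimethyl-2H-chromen-6-yl)[2-(3-methylbut-2-en-1-yl)-3-(triisopropylsilyloxy)phenyl]methanone
Product: 22 cudraphenone A
Conditions: TBAF (1.2 equiv), AcOH (1.2 equiv), THF, 0 °C → rt
Reagents that add atoms: none
Why: Fluoride-mediated cleavage of the aryl silyl ether, driven by the strong Si–F bond and buffered with acetic acid, should free the ring-A phenol without exposing the ortho-prenyl phenol or the chromene to strong acid or base.

Compound list
1 | 1,3-dibromobenzene | Brc1cccc(Br)c1 | starting material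
2 | prenyl bromide (1-bromo-3-methylbut-2-ene) | CC(C)=CCBr | starting material
3 | (2,6-dibromophenyl)lithium (formed in situ) | [Li]c1c(Br)cccc1Br | intermediate
4 | 1,3-dibromo-2-(3-methylbut-2-en-1-yl)benzene | CC(C)=CCc1c(Br)cccc1Br | intermediate
5 | [3-bromo-2-(3-methylbut-2-en-1-yl)phenyl]lithium (formed in situ) | CC(C)=CCc1c([Li])cccc1Br | intermediate
6 | lithium [3-bromo-2-(3-methylbut-2-en-1-yl)phenyl]trimethoxyborate (formed in situ) | [Li+].CO[B-](OC)(OC)c1cccc(Br)c1CC=C(C)C | intermediate
7 | 3-bromo-2-(3-methylbut-2-en-1-yl)phenol | CC(C)=CCc1c(O)cccc1Br | intermediate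
8 | [3-bromo-2-(3-methylbut-2-en-1-yl)phenoxy]tri(propan-2-yl)silane | CC(C)=CCc1c(O[Si](C(C)C)(C(C)C)C(C)C)cccc1Br | intermediate
9 | 5-bromo-2,4-difluorobenzoic acid | OC(=O)c1cc(Br)c(F)cc1F | starting material
10 | (5-bromo-2,4-difluorophenyl)(1H-imidazol-1-yl)methanone (formed in situ) | O=C(c1cc(Br)c(F)cc1F)n1ccnc1 | intermediate
11 | 5-bromo-2,4-difluoro-N-methoxy-N-methylbenzamide | CON(C)C(=O)c1cc(Br)c(F)cc1F | intermediate
12 | 2-methylbut-3-yn-2-ol | CC(C)(O)C#C | starting material
13 | 2,4-difluoro-5-(3-hydroxy-3-methylbut-1-yn-1-yl)-N-methoxy-N-methylbenzamide | CON(C)C(=O)c1cc(C#CC(C)(C)O)c(F)cc1F | intermediate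
14 | [2-(3-methylbut-2-en-1-yl)-3-(triisopropylsilyloxy)phenyl]lithium (formed in situ) | CC(C)=CCc1c(O[Si](C(C)C)(C(C)C)C(C)C)cccc1[Li] | intermediate
15 | chloromagnesium alkoxide of 13 (formed in situ) | CON(C)C(=O)c1cc(C#CC(C)(C)O[Mg]Cl)c(F)cc1F | intermediate
16 | [2,4-difluoro-5-(3-hydroxy-3-methylbut-1-yn-1-yl)phenyl][2-(3-methylbut-2-en-1-yl)-3-(triisopropylsilyloxy)phenyl]methanone | CC(C)=CCc1c(O[Si](C(C)C)(C(C)C)C(C)C)cccc1C(=O)c1cc(C#CC(C)(C)O)c(F)cc1F | intermediate
17 | (Z)-[2,4-difluoro-5-(3-hydroxy-3-methylbut-1-en-1-yl)phenyl][2-(3-methylbut-2-en-1-yl)-3-(triisopropylsilyloxy)phenyl]methanone | CC(C)=CCc1c(O[Si](C(C)C)(C(C)C)C(C)C)cccc1C(=O)c1cc(/C=C\C(C)(C)O)c(F)cc1F | intermediate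
18 | sodium alkoxide of 17 (formed in situ) | CC(C)=CCc1c(O[Si](C(C)C)(C(C)C)C(C)C)cccc1C(=O)c1cc(/C=C\C(C)(C)[O-])c(F)cc1F.[Na+] | intermediate
19 | (7-fluoro-2,2-dimethyl-2H-chromen-6-yl)[2-(3-methylbut-2-en-1-yl)-3-(triisopropylsilyloxy)phenyl]methanone | CC(C)=CCc1c(O[Si](C(C)C)(C(C)C)C(C)C)cccc1C(=O)c1cc2c(cc1F)OC(C)(C)C=C2 | intermediate
20 | {2,2-dimethyl-7-[2-(methylsulfonyl)ethoxy]-2H-chromen-6-yl}[2-(3-methylbut-2-en-1-yl)-3-(triisopropylsilyloxy)phenyl]methanone (formed in situ) | CC(C)=CCc1c(O[Si](C(C)C)(C(C)C)C(C)C)cccc1C(=O)c1cc2c(cc1OCCS(C)(=O)=O)OC(C)(C)C=C2 | intermediate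
21 | (7-hydroxy-2,2-dimethyl-2H-chromen-6-yl)[2-(3-methylbut-2-en-1-yl)-3-(triisopropylsilyloxy)phenyl]methanone | CC(C)=CCc1c(O[Si](C(C)C)(C(C)C)C(C)C)cccc1C(=O)c1cc2c(cc1O)OC(C)(C)C=C2 | intermediate
22 | cudraphenone A, (7-hydroxy-2,2-dimethyl-2H-chromen-6-yl)[3-hydroxy-2-(3-methylbut-2-en-1-yl)phenyl]methanone | CC(C)=CCc1c(O)cccc1C(=O)c1cc2c(cc1O)OC(C)(C)C=C2 | target

Total step count: 10.
Longest linear sequence: 8 steps (1, 2, 3, 6, 7, 8, 9, 10); the ring-B branch (4, 5) joins at step 6.

Steps most likely to fail

1. Step 8. The hindered tertiary alkoxide may close slowly, so that attack of one molecule's alkoxide on the ortho C–F bond of another, or base- and fluoride-induced loss of the silyl ether, overtakes ring closure. The fallback closes the pyran before the diaryl ketone exists. It sets out from 13: Lindlar semihydrogenation gives (Z)-2,4-difluoro-5-(3-hydroxy-3-methylbut-1-en-1-yl)-N-methoxy-N-methylbenzamide F1. NaH in DMF (rt to 60 °C) then closes the ring by displacement of the fluoride para to the carboxamide and gives 7-fluoro-N-methoxy-N,2,2-trimethyl-2H-chromene-6-carboxamide F2; this small amide carries no silyl ether and no ketone and can be pushed harder. Addition of aryllithium 14 (from 8 and n-BuLi, as in step 6) to F2 gives 19, where the route is rejoined; the chromene then enters the fragment union as a finished building block.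

2. Step 6. The aryllithium may act as a base toward the acidic ring hydrogen between the two fluorines, or attack a ring fluorine, instead of substituting at the amide, and the aggregated magnesium alkoxide may react incompletely. The fallback replaces acyl substitution by addition to an aldehyde, which should outrun these processes, followed by oxidation. It sets out from 8: aryllithium 14 is added at −78 °C to commercial 5-bromo-2,4-difluorobenzaldehyde to give racemic (5-bromo-2,4-difluorophenyl)[2-(3-methylbut-2-en-1-yl)-3-(triisopropylsilyloxy)phenyl]methanol F3. Oxidation of this diaryl carbinol with MnO2 in CH2Cl2 gives (5-bromo-2,4-difluorophenyl)[2-(3-methylbut-2-en-1-yl)-3-(triisopropylsilyloxy)phenyl]methanone F4. Sonogashira coupling of F4 with 12 (PdCl2(PPh3)2, CuI, Et3N, 50 °C) returns to the route at 16.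

3. Step 9. Displacement may be sluggish because the chromene oxygen para to the ketone damps the activation of C7–F, and the sulfonyl alkoxide may fragment to vinyl sulfone before it attacks. The fallback uses a more nucleophilic, non-fragmenting alkoxide and unmasks the phenol in a separate catalytic step. It sets out from 19: sodium allyloxide (allyl alcohol, NaH, THF/DMF, rt to 50 °C) gives [2,2-dimethyl-7-(prop-2-en-1-yloxy)-2H-chromen-6-yl][2-(3-methylbut-2-en-1-yl)-3-(triisopropylsilyloxy)phenyl]methanone F5. Palladium-catalysed deallylation (Pd(PPh3)4, morpholine, THF, rt; Tsuji–Trost transfer of the allyl group to the amine) then returns to the route at 21; the prenyl and chromene alkenes carry no leaving group and should not be affected.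

Further compounds
F1 | step 8 | (Z)-2,4-difluoro-5-(3-hydroxy-3-methylbut-1-en-1-yl)-N-methoxy-N-methylbenzamide | CON(C)C(=O)c1cc(/C=C\C(C)(C)O)c(F)cc1F
F2 | step 8 | 7-fluoro-N-methoxy-N,2,2-trimethyl-2H-chromene-6-carboxamide | CON(C)C(=O)c1cc2c(cc1F)OC(C)(C)C=C2
F3 | step 6 | (5-bromo-2,4-difluorophenyl)[2-(3-methylbut-2-en-1-yl)-3-(triisopropylsilyloxy)phenyl]methanol (racemic) | CC(C)=CCc1c(O[Si](C(C)C)(C(C)C)C(C)C)cccc1C(O)c1cc(Br)c(F)cc1F
F4 | step 6 | (5-bromo-2,4-difluorophenyl)[2-(3-methylbut-2-en-1-yl)-3-(triisopropylsilyloxy)phenyl]methanone | CC(C)=CCc1c(O[Si](C(C)C)(C(C)C)C(C)C)cccc1C(=O)c1cc(Br)c(F)cc1F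
F5 | step 9 | [2,2-dimethyl-7-(prop-2-en-1-yloxy)-2H-chromen-6-yl][2-(3-methylbut-2-en-1-yl)-3-(triisopropylsilyloxy)phenyl]methanone | CC(C)=CCc1c(O[Si](C(C)C)(C(C)C)C(C)C)cccc1C(=O)c1cc2c(cc1OCC=C)OC(C)(C)C=C2
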